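The chroman is opened at two bonds of its dihydropyran ring, C4–C4a and C8a–O1. C4a and C8a are neighbouring benzene carbons, and the C4–C3–C2–O1 chain that bridges them is supplied as a γ-bromo tertiary alcohol which already holds the C2 stereocentre and the whole triene side chain. A single palladium/norbornene operation on an aryl iodide (iodine at C8a, hydrogen at C4a, a protected oxygen at C8 as the blocking ortho group) should alkylate C4a and then etherify C8a, closing the ring. The iodide comes from 4-methylcatechol in two steps, the (S)-bromo-carbinol from geranylgeraniol in three; acid removes the two MOM groups at the end.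

Key step: step 6

Remarks on the chemistry:
- Chroman numbering (O1, C2, C3, C4, C4a, C5–C8, C8a) is used for the target; benzene intermediates carry their own locants.
- C2 of the target is S. It originates as C3 of the (2S,3S)-epoxy alcohol made with L-(+)-diethyl tartrate. The descriptor stays S from 6 to 10 because the ranking O > CH2CH2X (later ring C3) > chain CH2 > CH3 never changes.
- The iodide must have iodine at the future C8a and its only ortho hydrogen at the future C4a, next to the methyl-bearing C5. Lithiation of 2 at C6 gives exactly this isomer.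
- The 1,3-diol is taken directly from the epoxy alcohol by hydride opening, which keeps the chain arm at three steps.

Step 1
Reactants: 1 4-methylcatechol
Product: 2 1,2-bis(methoxymethoxy)-4-methylbenzene
Conditions: NaH (2.4 equiv), MOMCl (2.4 equiv), DMF, 0 °C → rt
Reagents that add atoms: chloromethyl methyl ether, COCCl
Why: Williamson-type O-alkylation of the catechol dianion with the α-chloro ether should give the bis-acetal, which is stable to the bases of steps 2 and 6 and is a strong directing group for step 2.

Step 2
Reactants: 2 1,2-bis(methoxymethoxy)-4-methylbenzene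
Product: 4 1-iodo-2,3-bis(methoxymethoxy)-5-methylbenzene, via aryllithium 3 (not isolated)
Conditions: n-BuLi, TMEDA, Et2O, 0 °C; then I2, THF, −78 °C → rt
Reagents that add atoms: iodine, II
Why: Directed ortho-metalation should remove H-6 of 2 (ortho to the C1 OMOM group) in preference to H-3, which is shielded between the other OMOM group and the methyl group, and iodine quench of the aryllithium then places iodine meta to the methyl group.

Step 3
Reactants: 5 (2E,6E,10E)-geranylgeraniol
Product: 6 [(2S,3S)-3-methyl-3-[(3E,7E)-4,8,12-trimethyltrideca-3,7,11-trien-1-yl]oxiran-2-yl]methanol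
Conditions: Ti(OiPr)4 (10 mol %), L-(+)-diethyl tartrate (12 mol %), t-BuOOH, 4 Å MS, CH2Cl2, −20 °C
Reagents that add atoms: tert-butyl hydroperoxide, CC(C)(C)OO
Why: Sharpless asymmetric epoxidation engages only the allylic alcohol, so the three remote alkenes stay intact, and the L-(+)-tartrate ligand directs oxygen to the face that gives the (2S,3S)-epoxide, which fixes the quaternary C–O carbon (future C2) as S.

Step 4
Reactants: 6 [(2S,3S)-3-methyl-3-[(3E,7E)-4,8,12-trimethyltrideca-3,7,11-trien-1-yl]oxiran-2-yl]methanol
Product: 7 (3S,6E,10E)-3,7,11,15-tetramethylhexadeca-6,10,14-triene-1,3-diol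
Conditions: Red-Al, THF, 0 °C → rt; aq. Rochelle salt
Reagents that add atoms: none
Why: In this hydroxyl-directed reductive opening of a 2,3-epoxy alcohol the alkoxyaluminate delivers hydride intramolecularly to C2, the less substituted epoxide carbon, so the C3–O bond and its configuration are kept and the 1,3-diol should result.

Step 5
Reactants: 7 (3S,6E,10E)-3,7,11,15-tetramethylhexadeca-6,10,14-triene-1,3-diol
Product: 8 (3S,6E,10E)-1-bromo-3,7,11,15-tetramethylhexadeca-6,10,14-trien-3-ol
Conditions: CBr4, PPh3, CH2Cl2, 0 °C
Reagents that add atoms: carbon tetrabromide, BrC(Br)(Br)Br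
Why: In the Appel reaction only the unhindered primary hydroxyl should form an alkoxyphosphonium ion and be displaced by bromide (SN2), while the crowded tertiary hydroxyl stays free under these neutral conditions.

Step 6
Reactants: 4 1-iodo-2,3-bis(methoxymethoxy)-5-methylbenzene; 8 (3S,6E,10E)-1-bromo-3,7,11,15-tetramethylhexadeca-6,10,14-trien-3-ol
Product: 9 (2S)-7,8-bis(methoxymethoxy)-2,5-dimethyl-2-[(3E,7E)-4,8,12-trimethyltrideca-3,7,11-trien-1-yl]-3,4-dihydro-2H-1-benzopyran
Conditions: Pd(OAc)2 (10 mol %), XPhos (20 mol %), norbornene (1 equiv), CsOPiv (30 mol %), Cs2CO3 (3 equiv), 1,4-dioxane, 100 °C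
Reagents that add atoms: none
Why: Proposed new method: Pd(0) inserts into the C–I bond of 4, norbornene inserts, and the only ortho C–H (future C4a, between the palladated carbon and the methyl-bearing carbon) is palladated with carboxylate assistance to an aryl–norbornyl palladacycle; SN2-type oxidative addition of the primary C–Br of 8 and C–C reductive elimination form C4–C4a, the now doubly ortho-substituted arene expels norbornene, and the tethered tertiary hydroxyl is deprotonated onto palladium at C8a so that C–O reductive elimination forms C8a–O1. The closest known reaction types are the palladium/norbornene annulation of aryl iodides with epoxides to 2,3-dihydrobenzofurans (same ortho-alkylation then ipso-etherification, one carbon shorter) and the palladium-catalysed cyclisation of 2-haloaryl-tethered tertiary alcohols to 2,2-disubstituted chromans. The six-membered dihydropyran ring closes by intramolecular O-arylation, that is C(sp2)–O reductive elimination from a seven-membered aryl(alkoxo)palladium(II) chelate. No stereocentre is formed, and C2 keeps its S configuration because only its O–H bond is exchanged and none of its bonds to carbon or oxygen is broken. The step needs a single alkylation at C4a and ipso C–O formation instead of reduction or Heck termination: the C8 OMOM group leaves one ortho C–H and is the second ortho substituent that drives norbornene extrusion, the tertiary alkoxide has no hydrogen on its carbinol carbon for β-hydride elimination, the trisubstituted chain alkenes are poor Heck partners, and the bulky biaryl phosphine favours C–O reductive elimination.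

Step 7
Reactants: 9 (2S)-7,8-bis(methoxymethoxy)-2,5-dimethyl-2-[(3E,7E)-4,8,12-trimethyltrideca-3,7,11-trien-1-yl]-3,4-dihydro-2H-1-benzopyran
Product: 10 (2S)-2,5-dimethyl-2-[(3E,7E)-4,8,12-trimethyltrideca-3,7,11-trien-1-yl]-3,4-dihydro-2H-1-benzopyran-7,8-diol
Conditions: HCl (ca. 1 M in MeOH), degassed, rt
Reagents that add atoms: none
Why: Acid-catalysed acetal solvolysis (transacetalisation of the two aryl MOM ethers to dimethoxymethane) should free both phenols at room temperature, where the trisubstituted alkenes and the chroman ether are expected to survive, and exclusion of air protects the catechol.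

Compound list
1 | 4-methylcatechol (4-methylbenzene-1,2-diol) | Cc1ccc(O)c(O)c1 | starting material
2 | 1,2-bis(methoxymethoxy)-4-methylbenzene | Cc1ccc(OCOC)c(OCOC)c1 | intermediate
3 | [2,3-bis(methoxymethoxy)-5-methylphenyl]lithium (not isolated) | Cc1cc([Li])c(OCOC)c(OCOC)c1 | intermediate
4 | 1-iodo-2,3-bis(methoxymethoxy)-5-methylbenzene | Cc1cc(I)c(OCOC)c(OCOC)c1 | intermediate
5 | (2E,6E,10E)-geranylgeraniol | CC(C)=CCC/C(C)=C/CC/C(C)=C/CC/C(C)=C/CO | starting material
6 | [(2S,3S)-3-methyl-3-[(3E,7E)-4,8,12-trimethyltrideca-3,7,11-trien-1-yl]oxiran-2-yl]methanol | CC(C)=CCC/C(C)=C/CC/C(C)=C/CC[C@]1(C)O[C@H]1CO | intermediate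
7 | (3S,6E,10E)-3,7,11,15-tetramethylhexadeca-6,10,14-triene-1,3-diol | CC(C)=CCC/C(C)=C/CC/C(C)=C/CC[C@@](O)(C)CCO | intermediate
8 | (3S,6E,10E)-1-bromo-3,7,11,15-tetramethylhexadeca-6,10,14-trien-3-ol | CC(C)=CCC/C(C)=C/CC/C(C)=C/CC[C@@](O)(C)CCBr | intermediate
9 | (2S)-7,8-bis(methoxymethoxy)-2,5-dimethyl-2-[(3E,7E)-4,8,12-trimethyltrideca-3,7,11-trien-1-yl]-3,4-dihydro-2H-1-benzopyran | CC(C)=CCC/C(C)=C/CC/C(C)=C/CC[C@@]1(C)CCc2c(C)cc(OCOC)c(OCOC)c2O1 | intermediate
10 | (2S)-2,5-dimethyl-2-[(3E,7E)-4,8,12-trimethyltrideca-3,7,11-trien-1-yl]-3,4-dihydro-2H-1-benzopyran-7,8-diol | CC(C)=CCC/C(C)=C/CC/C(C)=C/CC[C@@]1(C)CCc2c(C)cc(O)c(O)c2O1 | target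

Total step count: 7
Longest linear sequence: 5 steps (steps 3, 4, 5, 6, 7, from geranylgeraniol)

Steps most likely to fail

Step 6 (Proposed new method). Palladation of the single ortho C–H, which lies next to the methyl-bearing carbon, may be too slow, so that the aryl–norbornyl palladium species is diverted into norbornene-retaining or reduced by-products. Alternatively, the arylpalladium formed after norbornene loss may be protonated before the hindered tertiary alkoxide binds and eliminates. The fallback uses known chemistry only; it sets out from 2 and 6 and comes back at 9.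
- Arene: 2 is brominated para to an OMOM group and ortho to the methyl group (NBS, MeCN, 0 °C) to 1-bromo-4,5-bis(methoxymethoxy)-2-methylbenzene F1. LDA (THF, −78 °C) removes the proton between bromine and OMOM to give [6-bromo-2,3-bis(methoxymethoxy)-5-methylphenyl]lithium F2, which is chlorinated with hexachloroethane to 1-bromo-2-chloro-3,4-bis(methoxymethoxy)-6-methylbenzene F3.
- Chain: 6 is converted with I2, PPh3 and imidazole into (2R,3S)-2-(iodomethyl)-3-methyl-3-[(3E,7E)-4,8,12-trimethyltrideca-3,7,11-trien-1-yl]oxirane F4. Zinc dust in ethanol then opens it reductively to (3S,6E,10E)-3,7,11,15-tetramethylhexadeca-1,6,10,14-tetraen-3-ol F5; the C–O bond at the stereocentre is untouched.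
- Coupling: hydroboration of the vinyl group of F5 with 9-BBN (THF, rt) gives the B-alkyl-9-BBN adduct F6. It is coupled in the same flask at the C–Br bond of F3 (B-alkyl Suzuki–Miyaura coupling; PdCl2(dppf), Cs2CO3, DMF/THF/H2O, 60 °C) to (3S,6E,10E)-1-[2-chloro-3,4-bis(methoxymethoxy)-6-methylphenyl]-3,7,11,15-tetramethylhexadeca-6,10,14-trien-3-ol F7.
- Ring closure: palladium-catalysed intramolecular O-arylation of the tertiary alcohol of F7 (Pd(OAc)2, tBuXPhos, Cs2CO3, toluene, 100 °C) gives 9.

Step 7. Protic acid may protonate the trisubstituted alkenes, leading to cyclisation or solvent addition along the chain, before the second acetal is cleaved, and the liberated catechol may oxidise. The fallback replaces acid solvolysis by a two-stage silyl exchange; it sets out from 9 and comes back at 10. TMSOTf with 2,2'-bipyridyl (CH2Cl2, 0 °C) converts the aryl MOM ethers under aprotic, amine-buffered conditions into (2S)-2,5-dimethyl-2-[(3E,7E)-4,8,12-trimethyltrideca-3,7,11-trien-1-yl]-7,8-bis(trimethylsilyloxy)-3,4-dihydro-2H-1-benzopyran F8. The labile aryl silyl ethers are then hydrolysed with water in THF at room temperature under argon to give 10.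

Step 5. Chemoselectivity between the two hydroxyls may be lost: adventitious HBr may ionise or dehydrate the tertiary carbinol, or the activated primary oxygen may be displaced intramolecularly to an oxetane. The fallback separates activation from substitution; it sets out from 7 and comes back at 8. Selective sulfonylation of the primary hydroxyl (TsCl, Et3N, DMAP cat., CH2Cl2, 0 °C) gives (3S,6E,10E)-3-hydroxy-3,7,11,15-tetramethylhexadeca-6,10,14-trien-1-yl 4-methylbenzenesulfonate F9. Displacement with LiBr in acetone at 50 °C then gives 8.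

Further compounds
F1 | step 6 | 1-bromo-4,5-bis(methoxymethoxy)-2-methylbenzene | Cc1cc(OCOC)c(OCOC)cc1Br
F2 | step 6 | [6-bromo-2,3-bis(methoxymethoxy)-5-methylphenyl]lithium (not isolated) | Cc1cc(OCOC)c(OCOC)c([Li])c1Br
F3 | step 6 | 1-bromo-2-chloro-3,4-bis(methoxymethoxy)-6-methylbenzene | Cc1cc(OCOC)c(OCOC)c(Cl)c1Br
F4 | step 6 | (2R,3S)-2-(iodomethyl)-3-methyl-3-[(3E,7E)-4,8,12-trimethyltrideca-3,7,11-trien-1-yl]oxirane | CC(C)=CCC/C(C)=C/CC/C(C)=C/CC[C@]1(C)O[C@H]1CI
F5 | step 6 | (3S,6E,10E)-3,7,11,15-tetramethylhexadeca-1,6,10,14-tetraen-3-ol | CC(C)=CCC/C(C)=C/CC/C(C)=C/CC[C@@](O)(C)C=C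
F6 | step 6 | 9-[(3R,6E,10E)-3-hydroxy-3,7,11,15-tetramethylhexadeca-6,10,14-trien-1-yl]-9-borabicyclo[3.3.1]nonane (not isolated; same spatial arrangement as F5, descriptor R because boron ranks below carbon) | CC(C)=CCC/C(C)=C/CC/C(C)=C/CC[C@@](O)(C)CCB1C2CCCC1CCC2
F7 | step 6 | (3S,6E,10E)-1-[2-chloro-3,4-bis(methoxymethoxy)-6-methylphenyl]-3,7,11,15-tetramethylhexadeca-6,10,14-trien-3-ol | CC(C)=CCC/C(C)=C/CC/C(C)=C/CC[C@@](O)(C)CCc1c(C)cc(OCOC)c(OCOC)c1Cl
F8 | step 7 | (2S)-2,5-dimethyl-2-[(3E,7E)-4,8,12-trimethyltrideca-3,7,11-trien-1-yl]-7,8-bis(trimethylsilyloxy)-3,4-dihydro-2H-1-benzopyran | CC(C)=CCC/C(C)=C/CC/C(C)=C/CC[C@@]1(C)CCc2c(C)cc(O[Si](C)(C)C)c(O[Si](C)(C)C)c2O1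
F9 | step 5 | (3S,6E,10E)-3-hydroxy-3,7,11,15-tetramethylhexadeca-6,10,14-trien-1-yl 4-methylbenzenesulfonate | CC(C)=CCC/C(C)=C/CC/C(C)=C/CC[C@@](O)(C)CCOS(=O)(=O)c1ccc(C)cc1
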